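## Retrosynthetic overview

1. The C8 ester is made last by Mitsunobu inversion of the 8-epi alcohol 17 with vanillic acid.
2. C3=C4 and C15 come from the C4 ketone 13 (Shapiro reaction, MeI); C5–H and the non-conjugated C1=C10 bond come from an asymmetric deconjugative protonation of silyl dienol ether 12.
3. The seven-membered ring (formed second) is closed at C1–C10 by intramolecular vinyllithium addition to a vinylogous ester, followed by 1,6-reduction of dienone 10.
4. C8–C9 comes from a Felkin-selective bromoallylation; C6–C7 and the first stereocenter (C7) come from an amine-catalysed enamine Michael addition to in situ 2-methylidenecyclopentane-1,3-dione.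
5. The five-membered ring (first) is bought as cyclopentane-1,3-dione; the other building blocks are formaldehyde, 3-methylbutanal, 2,3-dibromopropene and vanillic acid.

Notation (one line): guaiane numbering is used in names (five-membered ring C1–C5, seven-membered ring C5–C10 plus C1, C14 on C10, C15 on C4; "15-nor" = no C15); the target is taken as the (5R,7R,8S) isomer read from the SMILES.

## Route

Step 1
Reactants: 1 cyclopentane-1,3-dione; 2 formaldehyde; 3 3-methylbutanal
Product: 5 (2R)-2-[(2,5-dioxocyclopentyl)methyl]-3-methylbutanal, via 2-methylidenecyclopentane-1,3-dione 4 (not isolated)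
Conditions: 1, aq. CH2O (1.0 equiv), CH2Cl2, rt, 30 min; then 3 (1.5 equiv), (R)-2-[diphenyl(trimethylsilyloxy)methyl]pyrrolidine (10 mol %), 0 °C, 24 h
Reagents that add atoms: none
Why: Knoevenagel condensation gives the highly electrophilic methylene dione 4, which the anti-E enamine of 3 attacks (enamine Michael addition, equally an inverse-demand hetero-Diels–Alder reaction) on the face away from the CPh2OSiMe3 group of the (R)-catalyst, setting C7 as R; 5 is isolated as its cyclic lactol tautomer.

Step 2
Reactants: 5 (2R)-2-[(2,5-dioxocyclopentyl)methyl]-3-methylbutanal; 6 2,3-dibromoprop-1-ene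
Product: 7 2-[(2R,3R)-5-bromo-3-hydroxy-2-(propan-2-yl)hex-5-en-1-yl]cyclopentane-1,3-dione
Conditions: Zn dust (2 equiv), THF/sat. aq. NH4Cl 1:1, 0 °C to rt
Reagents that add atoms: none
Why: Aqueous Barbier allylation of the lactol-masked aldehyde; Felkin–Anh attack anti to the isopropyl group gives the (8R) carbinol (O8 cis to the isopropyl group in the later ring) as the major diastereomer, the minor epimer being removed by chromatography at 8.

Step 3
Reactants: 7 2-[(2R,3R)-5-bromo-3-hydroxy-2-(propan-2-yl)hex-5-en-1-yl]cyclopentane-1,3-dione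
Product: 8 2-[(2R,3R)-5-bromo-3-hydroxy-2-(propan-2-yl)hex-5-en-1-yl]-3-methoxycyclopent-2-en-1-one
Conditions: Me3SiCHN2 (1.2 equiv), PhMe/MeOH 4:1, 0 °C
Reagents that add atoms: (trimethylsilyl)diazomethane, C[Si](C)(C)C=[N+]=[N-]
Why: O-methylation of the acidic enol (pKa about 5) of the symmetric 2-alkyl-1,3-dione by the diazoalkane gives a single vinylogous ester and leaves the secondary alcohol untouched.

Step 4
Reactants: 8 2-[(2R,3R)-5-bromo-3-hydroxy-2-(propan-2-yl)hex-5-en-1-yl]-3-methoxycyclopent-2-en-1-one
Product: 10 (7R,8R)-8-hydroxy-15-norguaia-1(5),10(14)-dien-4-one, via tertiary carbinol adduct 9 (not isolated)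
Conditions: t-BuLi (3.1 equiv), THF, −78 °C, 1 h; then 1 M HCl, THF, 0 °C
Reagents that add atoms: water, O
Why: Bromine–lithium exchange and intramolecular 1,2-addition of the vinyllithium to the vinylogous ester carbonyl (Stork–Danheiser sequence run as a Parham-type anionic cyclization) closes the seven-membered ring at C1–C10, and acid hydrolysis with loss of methanol transposes the enone to C4; no stereocenter is created.

Step 5
Reactants: 10 (7R,8R)-8-hydroxy-15-norguaia-1(5),10(14)-dien-4-one
Product: 12 (7R,8R)-4,8-bis(triethylsilyloxy)-15-norguaia-1(10),4-diene, via dilithium dienolate 11 (not isolated)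
Conditions: Li (2.1 equiv), NH3(l)/THF, −78 °C; evaporate NH3; Et3SiCl (2.5 equiv), Et3N, THF, −78 to 0 °C
Reagents that add atoms: chlorotriethylsilane, CC[Si](CC)(CC)Cl
Why: Dissolving-metal (Birch-type) 1,6-reduction of the linear dienone puts the hydrogen on the terminal methylene (C14 becomes the methyl group, the proton coming from O8–H), and the lithium dienolate is trapped on oxygen as the silyl dienol ether, which also protects O8.

Step 6
Reactants: 12 (7R,8R)-4,8-bis(triethylsilyloxy)-15-norguaia-1(10),4-diene
Product: 13 (5S,7R,8R)-8-(triethylsilyloxy)-15-norguai-1(10)-en-4-one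
Conditions: (R)-3,3′-bis(2,4,6-triisopropylphenyl)-1,1′-binaphthyl-2,2′-diyl N-triflylphosphoramide (5 mol %; the enantiomer that protonates the C5 face syn to the C7 isopropyl group is chosen by screening), MeOH (1.1 equiv, slow addition), PhMe, −78 °C
Reagents that add atoms: none
Why: Proposed new method: catalytic asymmetric deconjugative α-protonation of a cyclic silyl dienol ether. The chiral strong Brønsted acid protonates the dienol ether kinetically at the α-carbon C5 inside its chiral ion pair (α-protonation is the kinetic site, as in the hydrolysis of steroidal dienol ethers to β,γ-unsaturated ketones). Methanol then takes the silyl group and regenerates the acid, so C5 is set (H syn to the isopropyl group, 5S in this ketone) and the tetrasubstituted C1=C10 bond stays out of conjugation. The closest known reaction is the chiral Brønsted acid-catalysed enantioselective protonation of silyl enol ethers of 2-aryl cyclic ketones with a stoichiometric achiral proton source.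

Step 7
Reactants: 13 (5S,7R,8R)-8-(triethylsilyloxy)-15-norguai-1(10)-en-4-one
Product: 14 (5S,7R,8R)-8-(triethylsilyloxy)-15-norguai-1(10)-en-4-one 2,4,6-triisopropylbenzenesulfonylhydrazone
Conditions: 2,4,6-(i-Pr)3C6H2SO2NHNH2 (1.1 equiv), THF, rt
Reagents that add atoms: 2,4,6-triisopropylbenzenesulfonohydrazide, CC(C)c1cc(C(C)C)c(S(=O)(=O)NN)c(C(C)C)c1
Why: Neutral condensation of the cyclopentanone with the sulfonyl hydrazide gives the E-hydrazone (sulfonamide nitrogen anti to the branched C5) without enolising the labile C5 position.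

Step 8
Reactants: 14 (5S,7R,8R)-8-(triethylsilyloxy)-15-norguai-1(10)-en-4-one 2,4,6-triisopropylbenzenesulfonylhydrazone
Product: 17 (5R,7R,8R)-guaia-1(10),3-dien-8-ol, via vinyllithium 15 (not isolated), via triethylsilyl ether 16 (not isolated)
Conditions: n-BuLi (2.2 equiv), THF/TMEDA, −78 to 0 °C; MeI (3 equiv), −78 °C to rt; then Bu4NF (1.5 equiv), THF, 0 °C
Reagents that add atoms: iodomethane, CI
Why: Shapiro reaction: deprotonation occurs only syn to the sulfonamide nitrogen (at C3), loss of sulfinate and N2 gives the C4 vinyllithium with the C3=C4 bond fixed, methylation installs C15 and fluoride removes the silyl ether; C5 is not touched.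

Step 9
Reactants: 17 (5R,7R,8R)-guaia-1(10),3-dien-8-ol; 18 4-hydroxy-3-methoxybenzoic acid (vanillic acid)
Product: 19 (5R,7R,8S)-guaia-1(10),3-dien-8-yl 4-hydroxy-3-methoxybenzoate
Conditions: PPh3 (1.5 equiv), DIAD (1.5 equiv), THF, 0 °C to rt
Reagents that add atoms: none
Why: Mitsunobu esterification: the carboxylic acid, more acidic than the phenol, is the nucleophile and displaces the activated C8–O with inversion (8R to 8S), giving the ester trans to the isopropyl group under neutral conditions that leave the skipped diene intact.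

## Compound list

1 | cyclopentane-1,3-dione | O=C1CCC(=O)C1 | starting material
2 | formaldehyde | C=O | starting material
3 | 3-methylbutanal | CC(C)CC=O | starting material
4 | 2-methylidenecyclopentane-1,3-dione | C=C1C(=O)CCC1=O | intermediate (not isolated)
5 | (2R)-2-[(2,5-dioxocyclopentyl)methyl]-3-methylbutanal (handled as its lactol) | O=C1CCC(=O)C1C[C@@H](C=O)C(C)C | intermediate
6 | 2,3-dibromoprop-1-ene | C=C(Br)CBr | starting material
7 | 2-[(2R,3R)-5-bromo-3-hydroxy-2-(propan-2-yl)hex-5-en-1-yl]cyclopentane-1,3-dione | O=C1CCC(=O)C1C[C@H](C(C)C)[C@H](O)CC(Br)=C | intermediate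
8 | 2-[(2R,3R)-5-bromo-3-hydroxy-2-(propan-2-yl)hex-5-en-1-yl]-3-methoxycyclopent-2-en-1-one | COC1=C(C[C@H](C(C)C)[C@H](O)CC(Br)=C)C(=O)CC1 | intermediate
9 | (7R,8R)-4-methoxy-15-norguaia-4,10(14)-diene-1,8-diol (either C1 epimer) | COC1=C2C[C@H](C(C)C)[C@H](O)CC(=C)C2(O)CC1 | intermediate (not isolated)
10 | (7R,8R)-8-hydroxy-15-norguaia-1(5),10(14)-dien-4-one | O[C@@H]2CC(=C)C3=C(C[C@@H]2C(C)C)C(=O)CC3 | intermediate
11 | dilithium (7R,8R)-15-norguaia-1(10),4-diene-4,8-diolate | [Li+].[Li+].[O-]C1=C2C[C@H](C(C)C)[C@H]([O-])CC(C)=C2CC1 | intermediate (not isolated)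
12 | (7R,8R)-4,8-bis(triethylsilyloxy)-15-norguaia-1(10),4-diene | CC[Si](CC)(CC)O[C@@H]2CC(C)=C3CCC(O[Si](CC)(CC)CC)=C3C[C@@H]2C(C)C | intermediate
13 | (5S,7R,8R)-8-(triethylsilyloxy)-15-norguai-1(10)-en-4-one (H5, isopropyl and O8 on one face) | CC[Si](CC)(CC)O[C@@H]2CC(C)=C3CCC(=O)[C@H]3C[C@@H]2C(C)C | intermediate
14 | 2,4,6-triisopropylbenzenesulfonylhydrazone of 13 | CC[Si](CC)(CC)O[C@@H]2CC(C)=C3CCC(=NNS(=O)(=O)c4c(C(C)C)cc(C(C)C)cc4C(C)C)[C@H]3C[C@@H]2C(C)C | intermediate
15 | (5R,7R,8R)-4-lithio-8-(triethylsilyloxy)-15-norguaia-1(10),3-diene | CC[Si](CC)(CC)O[C@@H]2CC(C)=C3CC=C([Li])[C@H]3C[C@@H]2C(C)C | intermediate (not isolated)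
16 | (5R,7R,8R)-8-(triethylsilyloxy)guaia-1(10),3-diene | CC[Si](CC)(CC)O[C@@H]2CC(C)=C3CC=C(C)[C@H]3C[C@@H]2C(C)C | intermediate (not isolated)
17 | (5R,7R,8R)-guaia-1(10),3-dien-8-ol | O[C@@H]2CC(C)=C3CC=C(C)[C@H]3C[C@@H]2C(C)C | intermediate
18 | 4-hydroxy-3-methoxybenzoic acid | COc1cc(C(=O)O)ccc1O | starting material
19 | (5R,7R,8S)-guaia-1(10),3-dien-8-yl 4-hydroxy-3-methoxybenzoate | COc1cc(C(=O)O[C@H]2CC(C)=C3CC=C(C)[C@H]3C[C@@H]2C(C)C)ccc1O | target

## Step count and risks

Total steps: 9. Longest linear sequence: 9 (from cyclopentane-1,3-dione).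

The three steps most likely to fail are steps 6, 4 and 9.

Step 6 (the new reaction) may give poor facial control at C5 or some γ-protonation to the conjugated enone. The fallback sets out from 10 and uses classical chemistry: Li in NH3(l)/THF at −78 °C followed by a rapid quench with solid NH4Cl gives, by kinetic α-protonation of the dienolate, the β,γ-unsaturated ketone (5S,7R,8R)-8-hydroxy-15-norguai-1(10)-en-4-one F3 together with its C5 epimer. The epimers are separated by chromatography, and silylation of F3 with Et3SiCl and imidazole in CH2Cl2 returns to the route at 13.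

Step 4 may fail through enolisation of the vinylogous ester or attack of t-BuLi on its carbonyl. The fallback sets out from 5 and closes the ring at C8–C9 instead of C1–C10. MeOH with pyridinium p-toluenesulfonate converts the lactol into the methyl acetal (3R)-2-methoxy-3-(propan-2-yl)-3,4,6,7-tetrahydrocyclopenta[b]pyran-5(2H)-one F1, which is itself a vinylogous ester. Addition of [3-(trimethylsilyl)prop-1-en-2-yl]magnesium bromide (from (2-bromoallyl)trimethylsilane and Mg) and mild aqueous acid gives the aldehyde allylsilane (2R)-3-methyl-2-({5-oxo-2-[3-(trimethylsilyl)prop-1-en-2-yl]cyclopent-1-en-1-yl}methyl)butanal F2. A fluoride-promoted intramolecular Hosomi–Sakurai allylation (Bu4NF, THF) then gives 10, the C8 epimer being separated, and the route continues from 10.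

Step 9 may fail by elimination or slow displacement at the hindered C8. The fallback sets out from 17 and replaces the substitution by oxidation, reagent-controlled reduction and acylation with retention. Dess–Martin periodinane buffered with NaHCO3 gives the ketone (5R,7R)-guaia-1(10),3-dien-8-one F4. Reduction with (R)-Me-CBS oxazaborolidine and BH3·SMe2 gives the trans alcohol (5R,7R,8S)-guaia-1(10),3-dien-8-ol F5. Acylation with 4-[(tert-butyldimethylsilyl)oxy]-3-methoxybenzoyl chloride and DMAP gives the protected ester (5R,7R,8S)-guaia-1(10),3-dien-8-yl 4-[(tert-butyldimethylsilyl)oxy]-3-methoxybenzoate F6, and Bu4NF buffered with AcOH returns to the route at 19.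

Further compounds
F1 | step 4 | (3R)-2-methoxy-3-(propan-2-yl)-3,4,6,7-tetrahydrocyclopenta[b]pyran-5(2H)-one | COC1OC2=C(C[C@@H]1C(C)C)C(=O)CC2
F2 | step 4 | (2R)-3-methyl-2-({5-oxo-2-[3-(trimethylsilyl)prop-1-en-2-yl]cyclopent-1-en-1-yl}methyl)butanal | O=C[C@H](CC1=C(C(=C)C[Si](C)(C)C)CCC1=O)C(C)C
F3 | step 6 | (5S,7R,8R)-8-hydroxy-15-norguai-1(10)-en-4-one | O[C@@H]2CC(C)=C3CCC(=O)[C@H]3C[C@@H]2C(C)C
F4 | step 9 | (5R,7R)-guaia-1(10),3-dien-8-one | O=C2CC(C)=C3CC=C(C)[C@H]3C[C@@H]2C(C)C
F5 | step 9 | (5R,7R,8S)-guaia-1(10),3-dien-8-ol | O[C@H]2CC(C)=C3CC=C(C)[C@H]3C[C@@H]2C(C)C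
F6 | step 9 | (5R,7R,8S)-guaia-1(10),3-dien-8-yl 4-[(tert-butyldimethylsilyl)oxy]-3-methoxybenzoate | COc1cc(C(=O)O[C@H]2CC(C)=C3CC=C(C)[C@H]3C[C@@H]2C(C)C)ccc1O[Si](C)(C)C(C)(C)C
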